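Retrosynthesis: with the acetyl and silyl helpers removed, the aryl ketone bond C4–C4a of ring C is cut (seco acid), then the benzylic ether bond O1–C2 (ring A phenol plus an (R)-β-hydroxy ester), then the C–C bond that holds the 1,1-dimethylallyl group on ring A (back to a prenyl ether of phloroglucinol) and C2–C3 (vanillin acetate plus a diazoacetate).
Forward: ring A is finished first (O-prenylation, aromatic Claisen rearrangement), the ring B chain is built from vanillin acetate, the two are joined through O1–C2, and ring C closes last by acylation of ring A.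
Enabling feature: C6, which bears the 1,1-dimethylallyl group, lies para to C8a–O1, so in the seco acid ring A is a 4-alkyl-3,5-dioxygenated phenyl ether with a local mirror plane; its two free carbons (future C4a and C8) are equivalent and both ortho to O1, so one closure builds ring C and fixes the side chain at C6 between O5 and O7 with no regiochemical control element.
Helpers: a 4'-O-acetyl group (keeps the benzylic C2–O bond from ionising during etherification and acylation) and two silyl ethers on ring A; they are removed in steps 9 and 10.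
Stereochemistry: C2 is set as the (R)-carbinol by asymmetric transfer hydrogenation and inverted to (S) by Mitsunobu etherification; no later step makes or breaks a bond at it.

Key step: step 8

Remark: the target is taken as the (2S)-flavanone drawn; chroman-4-one numbering (O1, C2 to C8a, 4' on ring B) is used for all intermediates.

Step 1
Reactants: 1 phloroglucinol (benzene-1,3,5-triol, 3 equiv); 2 prenol (3-methylbut-2-en-1-ol)
Product: 3 5-[(3-methylbut-2-en-1-yl)oxy]benzene-1,3-diol
Conditions: PPh3, DIAD, THF, 0 °C to rt
Reagents that add atoms: none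
Why: Mitsunobu O-alkylation of the acidic phenol under neutral conditions should avoid the C-prenylation that phloroglucinol suffers with prenyl halide and base, and the excess of cheap 1 should hold the reaction at the monoether.

Step 2
Reactants: 3 5-[(3-methylbut-2-en-1-yl)oxy]benzene-1,3-diol
Product: 4 2-(2-methylbut-3-en-2-yl)benzene-1,3,5-triol
Conditions: N,N-diethylaniline, 170 °C, sealed tube, argon
Reagents that add atoms: none
Why: Aromatic Claisen rearrangement ([3,3]-sigmatropic shift with allyl inversion); the two ortho positions of the prenyloxy group in 3 are equivalent, so the 1,1-dimethylallyl group should arrive on a carbon between two oxygens and tautomerisation should give the symmetric triol.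

Step 3
Reactants: 5 vanillin acetate (4-formyl-2-methoxyphenyl acetate); 6 tert-butyl diazoacetate
Product: 7 tert-butyl 3-(4-acetoxy-3-methoxyphenyl)-3-oxopropanoate
Conditions: NbCl5 (5 mol%), CH2Cl2, rt
Reagents that add atoms: none
Why: Roskamp reaction: the diazo carbon adds to the Lewis acid-activated aldehyde and a 1,2-hydride shift with loss of nitrogen should give the β-keto ester in one step without touching the aryl acetate.

Step 4
Reactants: 7 tert-butyl 3-(4-acetoxy-3-methoxyphenyl)-3-oxopropanoate
Product: 8 tert-butyl (3R)-3-(4-acetoxy-3-methoxyphenyl)-3-hydroxypropanoate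
Conditions: RuCl[(R,R)-TsDPEN](p-cymene) (1 mol%), HCO2H/Et3N (5:2), 30 °C
Reagents that add atoms: none
Why: Noyori asymmetric transfer hydrogenation of an aryl ketone; the (R,R)-ligand should deliver hydride to the face that gives the (R)-carbinol (the same sense as acetophenone to (R)-1-phenylethanol, with CH2CO2t-Bu in the place of methyl), which sets the stereocenter that becomes C2.

Step 5
Reactants: 4 2-(2-methylbut-3-en-2-yl)benzene-1,3,5-triol (1.2 equiv); 8 tert-butyl (3R)-3-(4-acetoxy-3-methoxyphenyl)-3-hydroxypropanoate
Product: 9 tert-butyl (3S)-3-(4-acetoxy-3-methoxyphenyl)-3-[3,5-dihydroxy-4-(2-methylbut-3-en-2-yl)phenoxy]propanoate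
Conditions: PPh3, DIAD, THF, 0 °C to rt
Reagents that add atoms: none
Why: Mitsunobu etherification: SN2 displacement of the oxyphosphonium ion with inversion should turn the (R)-alcohol into the (S)-aryl ether, the hydroxyl para to the quaternary carbon being the only unhindered one of 4, while the 4-acetoxy group disfavours ionisation of the benzylic centre.

Step 6
Reactants: 9 tert-butyl (3S)-3-(4-acetoxy-3-methoxyphenyl)-3-[3,5-dihydroxy-4-(2-methylbut-3-en-2-yl)phenoxy]propanoate
Product: 10 tert-butyl (3S)-3-(4-acetoxy-3-methoxyphenyl)-3-[3,5-bis(tert-butyldimethylsilyloxy)-4-(2-methylbut-3-en-2-yl)phenoxy]propanoate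
Conditions: TBSOTf, 2,6-lutidine, CH2Cl2, −40 to 0 °C
Reagents that add atoms: tert-butyldimethylsilyl trifluoromethanesulfonate, CC(C)(C)[Si](C)(C)OS(=O)(=O)C(F)(F)F
Why: Silylation with a silyl triflate and a hindered pyridine base should reach both hindered phenols at low temperature and mask them for the acylating medium of step 8, leaving the tert-butyl ester and the aryl acetate untouched.

Step 7
Reactants: 10 tert-butyl (3S)-3-(4-acetoxy-3-methoxyphenyl)-3-[3,5-bis(tert-butyldimethylsilyloxy)-4-(2-methylbut-3-en-2-yl)phenoxy]propanoate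
Product: 12 (3S)-3-(4-acetoxy-3-methoxyphenyl)-3-[3,5-bis(tert-butyldimethylsilyloxy)-4-(2-methylbut-3-en-2-yl)phenoxy]propanoic acid, via trimethylsilyl ester 11 (not isolated)
Conditions: TMSOTf, 2,6-lutidine, CH2Cl2, 0 °C; then pH 5 aqueous buffer
Reagents that add atoms: trimethylsilyl trifluoromethanesulfonate, C[Si](C)(C)OS(=O)(=O)C(F)(F)F (its atoms are kept only in intermediate 11)
Why: Silyl triflate-mediated cleavage of a tert-butyl ester (alkyl–oxygen fission with loss of isobutene, buffered by 2,6-lutidine) followed by hydrolysis of the silyl ester should free the acid without hydroxide (β-elimination of the aryloxide, loss of the acetate) and without strong protic acid.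

Step 8
Reactants: 12 (3S)-3-(4-acetoxy-3-methoxyphenyl)-3-[3,5-bis(tert-butyldimethylsilyloxy)-4-(2-methylbut-3-en-2-yl)phenoxy]propanoic acid
Product: 14 (2S)-2-(4-acetoxy-3-methoxyphenyl)-5,7-bis(tert-butyldimethylsilyloxy)-6-(2-methylbut-3-en-2-yl)chroman-4-one, via mixed trifluoroacetic anhydride 13 (not isolated)
Conditions: TFAA, CH2Cl2, 0 °C; aqueous NaHCO3 work-up
Reagents that add atoms: trifluoroacetic anhydride, O=C(OC(=O)C(F)(F)F)C(F)(F)F (its atoms are kept only in intermediate 13)
Why: The acid is converted into mixed anhydride 13, an acylium equivalent, which is attacked by a free carbon of ring A (ortho to the ether oxygen, ortho and para to the two silyloxy groups) to give an arenium ion that loses a proton and leaves the aryl ketone bond C4–C4a. The closest known reaction type is the intramolecular Friedel–Crafts acylation of 3-aryloxypropanoic and 3-aryl-3-aryloxypropanoic acids to chroman-4-ones and flavanones. Ring C closes in the 6-exo-trig mode. No stereocenter is formed; C2 should keep the configuration set in steps 4 and 5 because no bond to it is made or broken and the 4'-acetoxy group suppresses ionisation of the benzylic C2–O1 bond. Site selectivity on ring A is not needed, since the two free carbons are equivalent by the local mirror plane and either closure places the 1,1-dimethylallyl group at C6. Ring A should win over ring B because it carries three oxygen donors and closes a six-membered ring, whereas ring B is deactivated by the acetoxy group and could only close a five-membered indanone.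

Step 9
Reactants: 14 (2S)-2-(4-acetoxy-3-methoxyphenyl)-5,7-bis(tert-butyldimethylsilyloxy)-6-(2-methylbut-3-en-2-yl)chroman-4-one
Product: 15 (2S)-2-(4-acetoxy-3-methoxyphenyl)-5,7-dihydroxy-6-(2-methylbut-3-en-2-yl)chroman-4-one
Conditions: TBAF/AcOH (1:1), THF, 0 °C
Reagents that add atoms: none
Why: Fluoride-mediated cleavage of aryl silyl ethers, buffered with acetic acid so that no phenoxide or enolate can open ring C by retro-oxa-Michael reaction and scramble C2.

Step 10
Reactants: 15 (2S)-2-(4-acetoxy-3-methoxyphenyl)-5,7-dihydroxy-6-(2-methylbut-3-en-2-yl)chroman-4-one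
Product: 16 (2S)-5,7-dihydroxy-2-(4-hydroxy-3-methoxyphenyl)-6-(2-methylbut-3-en-2-yl)chroman-4-one (CNP0279383.1)
Conditions: NH4OAc, MeOH/H2O (4:1), rt
Reagents that add atoms: none
Why: Neutral solvolysis of an aryl acetate with ammonium acetate in aqueous methanol should free the 4'-hydroxyl without the base that opens 5-hydroxyflavanones to chalcones and without the acid that endangers the 1,1-dimethylallyl phenol.

Compound list
1 | phloroglucinol (benzene-1,3,5-triol) | Oc1cc(O)cc(O)c1 | starting material
2 | prenol (3-methylbut-2-en-1-ol) | CC(C)=CCO | starting material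
3 | 5-[(3-methylbut-2-en-1-yl)oxy]benzene-1,3-diol | CC(C)=CCOc1cc(O)cc(O)c1 | intermediate
4 | 2-(2-methylbut-3-en-2-yl)benzene-1,3,5-triol | C=CC(C)(C)c1c(O)cc(O)cc1O | intermediate
5 | vanillin acetate (4-formyl-2-methoxyphenyl acetate) | COc1cc(C=O)ccc1OC(C)=O | starting material
6 | tert-butyl diazoacetate | CC(C)(C)OC(=O)C=[N+]=[N-] | starting material
7 | tert-butyl 3-(4-acetoxy-3-methoxyphenyl)-3-oxopropanoate | COc1cc(ccc1OC(C)=O)C(=O)CC(=O)OC(C)(C)C | intermediate
8 | tert-butyl (3R)-3-(4-acetoxy-3-methoxyphenyl)-3-hydroxypropanoate | COc1cc(ccc1OC(C)=O)[C@H](O)CC(=O)OC(C)(C)C | intermediate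
9 | tert-butyl (3S)-3-(4-acetoxy-3-methoxyphenyl)-3-[3,5-dihydroxy-4-(2-methylbut-3-en-2-yl)phenoxy]propanoate | COc1cc(ccc1OC(C)=O)[C@@H](Oc1cc(O)c(c(O)c1)C(C)(C)C=C)CC(=O)OC(C)(C)C | intermediate
10 | tert-butyl (3S)-3-(4-acetoxy-3-methoxyphenyl)-3-[3,5-bis(tert-butyldimethylsilyloxy)-4-(2-methylbut-3-en-2-yl)phenoxy]propanoate | COc1cc(ccc1OC(C)=O)[C@@H](Oc1cc(O[Si](C)(C)C(C)(C)C)c(c(O[Si](C)(C)C(C)(C)C)c1)C(C)(C)C=C)CC(=O)OC(C)(C)C | intermediate
11 | trimethylsilyl (3S)-3-(4-acetoxy-3-methoxyphenyl)-3-[3,5-bis(tert-butyldimethylsilyloxy)-4-(2-methylbut-3-en-2-yl)phenoxy]propanoate | COc1cc(ccc1OC(C)=O)[C@@H](Oc1cc(O[Si](C)(C)C(C)(C)C)c(c(O[Si](C)(C)C(C)(C)C)c1)C(C)(C)C=C)CC(=O)O[Si](C)(C)C | intermediate (not isolated)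
12 | (3S)-3-(4-acetoxy-3-methoxyphenyl)-3-[3,5-bis(tert-butyldimethylsilyloxy)-4-(2-methylbut-3-en-2-yl)phenoxy]propanoic acid | COc1cc(ccc1OC(C)=O)[C@@H](Oc1cc(O[Si](C)(C)C(C)(C)C)c(c(O[Si](C)(C)C(C)(C)C)c1)C(C)(C)C=C)CC(=O)O | intermediate
13 | mixed anhydride of 12 with trifluoroacetic acid | COc1cc(ccc1OC(C)=O)[C@@H](Oc1cc(O[Si](C)(C)C(C)(C)C)c(c(O[Si](C)(C)C(C)(C)C)c1)C(C)(C)C=C)CC(=O)OC(=O)C(F)(F)F | intermediate (not isolated)
14 | (2S)-2-(4-acetoxy-3-methoxyphenyl)-5,7-bis(tert-butyldimethylsilyloxy)-6-(2-methylbut-3-en-2-yl)chroman-4-one | COc1cc(ccc1OC(C)=O)[C@@H]1CC(=O)c2c(O1)cc(O[Si](C)(C)C(C)(C)C)c(c2O[Si](C)(C)C(C)(C)C)C(C)(C)C=C | intermediate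
15 | (2S)-2-(4-acetoxy-3-methoxyphenyl)-5,7-dihydroxy-6-(2-methylbut-3-en-2-yl)chroman-4-one | COc1cc(ccc1OC(C)=O)[C@@H]1CC(=O)c2c(O1)cc(O)c(c2O)C(C)(C)C=C | intermediate
16 | (2S)-5,7-dihydroxy-2-(4-hydroxy-3-methoxyphenyl)-6-(2-methylbut-3-en-2-yl)chroman-4-one | COc1cc(ccc1O)[C@@H]1CC(=O)c2c(O1)cc(O)c(c2O)C(C)(C)C=C | target

Total step count: 10. Longest linear sequence: 8 steps (steps 1, 2, 5, 6, 7, 8, 9, 10; the branch through steps 3 and 4 is equally long).

Steps most likely to fail

Step 5 is judged the most exposed. The etherification may take place at one of the hindered hydroxyls or twice, the benzylic oxyphosphonium ion may ionise in part and erode the configurational purity, and elimination to the cinnamate may compete. The fallback differentiates the phenols by protection before the coupling instead of by rate. Setting out from 4, exhaustive silylation (TBSOTf, 2,6-lutidine, CH2Cl2) should give 1,3,5-tris(tert-butyldimethylsilyloxy)-2-(2-methylbut-3-en-2-yl)benzene F1. One equivalent of TBAF in THF at −78 °C should then cleave the only silyl ether that is not flanked by the quaternary carbon and give 3,5-bis(tert-butyldimethylsilyloxy)-4-(2-methylbut-3-en-2-yl)phenol F2. Mitsunobu etherification of F2 with 8 (PPh3, DIAD, THF) has a single hydroxyl to choose from and comes back to the route at 10.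

Step 8 is the second. The very electron-rich ring A may be protonated at the carbon that bears the 1,1-dimethylallyl group, with loss or migration of that group, and acid-induced desilylation followed by O-trifluoroacetylation may deactivate the ring before it is acylated. The fallback reverses the polarity of the bond formation (aryl anion onto an amide, Parham-type cyclisation) so that no acid is present. Setting out from 12, coupling with MeNHOMe·HCl (EDC, HOBt, i-Pr2NEt, CH2Cl2) should give (3S)-3-(4-acetoxy-3-methoxyphenyl)-3-[3,5-bis(tert-butyldimethylsilyloxy)-4-(2-methylbut-3-en-2-yl)phenoxy]-N-methoxy-N-methylpropanamide F3. NIS in MeCN at 0 °C should iodinate one of the two equivalent free carbons of ring A and give the corresponding 2-iodophenoxy amide F4. With t-BuLi (2 equiv) in THF at −100 °C, iodine–lithium exchange and addition of the aryllithium to the amide through a six-membered transition state should outrun attack on the aryl acetate and silyl migration from the neighbouring oxygen, and work-up returns the route at 14.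

Step 2 is the third. The freshly formed ortho-hydroxy 1,1-dimethylallyl arene may react further at the temperature of the rearrangement (abnormal Claisen rearrangement, ring closure of a phenol onto the alkene), and the triol may be oxidised. The fallback runs the rearrangement under trapping conditions. Setting out from 3, heating in N,N-diethylaniline with butanoic anhydride at 185 °C should acylate each phenol as it is present or formed and give 2-(2-methylbut-3-en-2-yl)benzene-1,3,5-triyl tributanoate F5. Ammonolysis (NH3, MeOH, 0 °C) should then release the triol and come back to the route at 4.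

Further compounds
F1 | step 5 | 1,3,5-tris(tert-butyldimethylsilyloxy)-2-(2-methylbut-3-en-2-yl)benzene | C=CC(C)(C)c1c(O[Si](C)(C)C(C)(C)C)cc(O[Si](C)(C)C(C)(C)C)cc1O[Si](C)(C)C(C)(C)C
F2 | step 5 | 3,5-bis(tert-butyldimethylsilyloxy)-4-(2-methylbut-3-en-2-yl)phenol | C=CC(C)(C)c1c(O[Si](C)(C)C(C)(C)C)cc(O)cc1O[Si](C)(C)C(C)(C)C
F3 | step 8 | (3S)-3-(4-acetoxy-3-methoxyphenyl)-3-[3,5-bis(tert-butyldimethylsilyloxy)-4-(2-methylbut-3-en-2-yl)phenoxy]-N-methoxy-N-methylpropanamide | COc1cc(ccc1OC(C)=O)[C@@H](Oc1cc(O[Si](C)(C)C(C)(C)C)c(c(O[Si](C)(C)C(C)(C)C)c1)C(C)(C)C=C)CC(=O)N(C)OC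
F4 | step 8 | (3S)-3-(4-acetoxy-3-methoxyphenyl)-3-[3,5-bis(tert-butyldimethylsilyloxy)-2-iodo-4-(2-methylbut-3-en-2-yl)phenoxy]-N-methoxy-N-methylpropanamide | COc1cc(ccc1OC(C)=O)[C@@H](Oc1cc(O[Si](C)(C)C(C)(C)C)c(c(O[Si](C)(C)C(C)(C)C)c1I)C(C)(C)C=C)CC(=O)N(C)OC
F5 | step 2 | 2-(2-methylbut-3-en-2-yl)benzene-1,3,5-triyl tributanoate | CCCC(=O)Oc1cc(OC(=O)CCC)c(c(OC(=O)CCC)c1)C(C)(C)C=C
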